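**Strategy.** The crowded ring A acid is never esterified; ring A is grown onto the depside carbonyl. The feature used is the oxygen pattern of ring A: C2–OH and C4–OMe are meta, with C3 between them, which is how a ketene carbonyl carbon and the oxygen-bearing carbon of an ynol ether end up after annulation. The ring B phenol is therefore carried as the aryl ester of (E)-3-pentylglutaconic acid, and its CH2COCl end is unmasked as a vinylketene. In one operation this ketene takes up methoxy(trimethylsilyl)acetylene, forms C2–C3, C4–C5 and C1–C2, closes ring A, and leaves silicon on C3 as the placeholder for chlorine.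

Key step: step 9

**Remarks on the chemistry.**
- Ring A is numbered C1 (bears the depside carbonyl), C2 (OH), C3 (Cl), C4 (OMe), C5 (H), C6 (pentyl).
- Precursor 11 is deliberately the (E) isomer, with the acid chloride on the sp3 carbon and the aryl ester on the alkene, trans to the CH2COCl arm.
- A (Z) half-ester, which is what opening of 3-pentylglutaconic anhydride by a phenol would deliver, would place the ketene beside the ester carbonyl and should collapse to a 6-aryloxy-2-pyranone. The glutaconate is therefore assembled by a stereodefined carbocupration.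
- With this placement the ketene arises by loss of HCl across the C(=O)–CH2 bond (that CH2 is also γ to the aryl ester), so no alkene geometry has to be set during the elimination.

**Route**

Step 1
Reactants: 1 olivetolic acid
Product: 2 tert-butyl 2,4-dihydroxy-6-pentylbenzoate
Conditions: tert-butyl 2,2,2-trichloroacetimidate (2 equiv), CH2Cl2/cyclohexane, rt
Reagents that add atoms: tert-butyl 2,2,2-trichloroacetimidate, CC(C)(C)OC(=N)C(Cl)(Cl)Cl
Why: Trichloroacetimidate tert-butylation alkylates the carboxyl oxygen through a tert-butyl cation transfer, so the hindered, decarboxylation-prone acid should be esterified at room temperature while the phenols stay free.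

Step 2
Reactants: 3 4-(tert-butyldimethylsilyloxy)but-1-yne; 4 pentylmagnesium bromide
Product: 6 (E)-3-[2-(tert-butyldimethylsilyloxy)ethyl]oct-2-enoic acid, via alkenylcopper 5 (not isolated)
Conditions: 4, CuBr·SMe2 (1 equiv), Et2O/Me2S, −45 °C; then 3, −45 → −25 °C; then HMPA, P(OEt)3 (cat.), CO2 (g), −40 °C → rt; cold dilute HCl to pH 3
Reagents that add atoms: carbon dioxide, O=C=O
Why: Normant syn-carbocupration should put pentyl on the internal alkyne carbon with copper cis to it on the terminus, and carboxylation of the alkenylcopper with retention then gives the acid with pentyl cis to CO2H, which fixes the (E) geometry that the key step needs.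

Step 3
Reactants: 6 (E)-3-[2-(tert-butyldimethylsilyloxy)ethyl]oct-2-enoic acid; 2 tert-butyl 2,4-dihydroxy-6-pentylbenzoate
Product: 7 tert-butyl 4-({(2E)-3-[2-(tert-butyldimethylsilyloxy)ethyl]oct-2-enoyl}oxy)-2-hydroxy-6-pentylbenzoate
Conditions: EDC·HCl (1.2 equiv), DMAP (0.1 equiv), CH2Cl2, 0 °C → rt
Reagents that add atoms: none
Why: Steglich-type carbodiimide esterification should acylate only the C4 hydroxyl of ring B, because the C2 hydroxyl is hydrogen-bonded to the neighbouring ester carbonyl and far less nucleophilic.

Step 4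
Reactants: 7 tert-butyl 4-({(2E)-3-[2-(tert-butyldimethylsilyloxy)ethyl]oct-2-enoyl}oxy)-2-hydroxy-6-pentylbenzoate
Product: 8 tert-butyl 4-({(2E)-3-[2-(tert-butyldimethylsilyloxy)ethyl]oct-2-enoyl}oxy)-2-(methoxymethoxy)-6-pentylbenzoate
Conditions: MOMCl (3 equiv), iPr2NEt (4 equiv), CH2Cl2, 0 → 40 °C
Reagents that add atoms: chloromethyl methyl ether, COCCl
Why: O-Alkylation of the remaining chelated phenol with the reactive α-chloro ether under amine base (acetal protection) should proceed without touching the aryl ester, and it removes the one hydroxyl that the ketene of step 9 could acylate.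

Step 5
Reactants: 8 tert-butyl 4-({(2E)-3-[2-(tert-butyldimethylsilyloxy)ethyl]oct-2-enoyl}oxy)-2-(methoxymethoxy)-6-pentylbenzoate
Product: 9 tert-butyl 4-{[(2E)-3-(2-hydroxyethyl)oct-2-enoyl]oxy}-2-(methoxymethoxy)-6-pentylbenzoate
Conditions: HF·pyridine, pyridine/THF, 0 °C → rt
Reagents that add atoms: none
Why: Fluoride-driven desilylation of the primary silyl ether under buffered conditions should leave the aryl ester, MOM ether and tert-butyl ester intact, and the alcohol cannot lactonise because it lies trans to the ester.

Step 6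
Reactants: 9 tert-butyl 4-{[(2E)-3-(2-hydroxyethyl)oct-2-enoyl]oxy}-2-(methoxymethoxy)-6-pentylbenzoate
Product: 10 (3E)-5-[4-(tert-butoxycarbonyl)-3-(methoxymethoxy)-5-pentylphenoxy]-5-oxo-3-pentylpent-3-enoic acid
Conditions: TEMPO (0.2 equiv), PhI(OAc)2 (2.2 equiv), MeCN/H2O, rt
Reagents that add atoms: water, O
Why: Oxoammonium (TEMPO) oxidation should take the primary alcohol through the aldehyde hydrate to the acid under nearly neutral conditions, which limits migration or E/Z isomerisation of the β,γ-double bond.

Step 7
Reactants: 10 (3E)-5-[4-(tert-butoxycarbonyl)-3-(methoxymethoxy)-5-pentylphenoxy]-5-oxo-3-pentylpent-3-enoic acid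
Product: 11 tert-butyl 4-{[(2E)-5-chloro-5-oxo-3-pentylpent-2-enoyl]oxy}-2-(methoxymethoxy)-6-pentylbenzoate
Conditions: 1-chloro-N,N,2-trimethylprop-1-en-1-amine (1.05 equiv), CH2Cl2, 0 °C → rt; used directly as a solution
Reagents that add atoms: 1-chloro-N,N,2-trimethylprop-1-en-1-amine, CC(C)=C(Cl)N(C)C
Why: Acid chloride formation with an α-chloroenamine is neutral, so no HCl should attack the MOM ether or tert-butyl ester and no base should trigger premature ketene formation or isomerise the alkene.

Step 8
Reactants: 12 chloroacetaldehyde dimethyl acetal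
Product: 14 methoxy(trimethylsilyl)acetylene, via lithium methoxyacetylide 13 (not isolated)
Conditions: LiNEt2 (3.1 equiv, from Et2NH and n-BuLi), THF, −78 → 0 °C; then Me3SiCl (2.1 equiv), −78 °C → rt; distillation
Reagents that add atoms: chlorotrimethylsilane, C[Si](C)(C)Cl
Why: Successive base-induced eliminations of methanol and HCl from the chloroacetal should give methoxyacetylene, which the excess amide deprotonates, and C-silylation of the acetylide then gives the silylated ynol ether, which has no β-hydrogen for a retro-ene loss on heating.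

Step 9
Reactants: 11 tert-butyl 4-{[(2E)-5-chloro-5-oxo-3-pentylpent-2-enoyl]oxy}-2-(methoxymethoxy)-6-pentylbenzoate; 14 methoxy(trimethylsilyl)acetylene
Product: 19 tert-butyl 4-{[2-hydroxy-4-methoxy-6-pentyl-3-(trimethylsilyl)benzoyl]oxy}-2-(methoxymethoxy)-6-pentylbenzoate, via vinylketene 15 (not isolated), via vinylcyclobutenone 16 (not isolated), via dienylketene 17 (not isolated), via cyclohexadienone 18 (not isolated)
Conditions: 14 (2 equiv), iPr2NEt (1.5 equiv), toluene, slow addition of 11, 0 °C → rt; filtration from the ammonium salt; then 100 °C (sealed vessel)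
Reagents that add atoms: none
Why: iPr2NEt should remove HCl across the C(=O)–CH2 bond of 11 (a CH2 doubly activated, being also γ to the aryl ester) to give vinylketene 15 with the (E) alkene untouched; the silyl-bearing alkyne carbon, the nucleophilic end of the ynol ether, then bonds to the ketene carbonyl carbon (C2–C3) and the methoxy carbon to the ketene α-carbon (C4–C5), giving cyclobutenone 16. On heating, 16 should open reversibly by four-electron electrocyclic cleavage of the former ketene C=C bond to dienylketene 17, and the isomer with the vinyl group turned inward closes ring A by thermal six-electron (disrotatory) electrocyclisation between C1 and the ketene carbon C2, after which dienone 18 tautomerises to phenol 19. The closest known reaction type is the Danheiser benzannulation of vinylketenes with alkoxyalkynes, combined with the familiar (2+2) addition of acid-chloride-derived ketenes to ynol ethers. No stereocentre remains in 19, since the sp3 centres of 16 and 18 are transient and racemic. The step needs regiocontrol in the (2+2) addition, secured by the polarisation of the alkyne (OMe donor and β-silicon both stabilise positive charge on the oxygen-bearing carbon), which puts OMe at C4 and SiMe3 at C3; it also needs periselectivity against closure of the ketene onto the ester carbonyl, secured by the trans arrangement of ketenyl and ester groups in 15. The new C2–OH is chelated to the depside carbonyl and flanked by SiMe3, so it should not be acylated by remaining ketene.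

Step 10
Reactants: 19 tert-butyl 4-{[2-hydroxy-4-methoxy-6-pentyl-3-(trimethylsilyl)benzoyl]oxy}-2-(methoxymethoxy)-6-pentylbenzoate
Product: 20 tert-butyl 4-[(3-chloro-2-hydroxy-4-methoxy-6-pentylbenzoyl)oxy]-2-(methoxymethoxy)-6-pentylbenzoate
Conditions: N-chlorosuccinimide (1.05 equiv), MeCN, 0 °C → rt, dark
Reagents that add atoms: N-chlorosuccinimide, O=C1CCC(=O)N1Cl
Why: Electrophilic ipso-chlorodesilylation should occur at C3 because the cationic intermediate there is stabilised by the β-silicon and by the flanking C2–OH and C4–OMe, and loss of the silyl group is faster than loss of a proton from C5.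

Step 11
Reactants: 20 tert-butyl 4-[(3-chloro-2-hydroxy-4-methoxy-6-pentylbenzoyl)oxy]-2-(methoxymethoxy)-6-pentylbenzoate
Product: 21 4-[(3-chloro-2-hydroxy-4-methoxy-6-pentylbenzoyl)oxy]-2-hydroxy-6-pentylbenzoic acid
Conditions: CF3CO2H/CH2Cl2, H2O (5 equiv), 0 °C → rt
Reagents that add atoms: none
Why: Acidolysis with trifluoroacetic acid should cleave the tert-butyl ester (as 2-methylpropene) and the MOM acetal in one operation, while the depside ester, the aryl chloride and the methyl ether are stable to these conditions.

**Compound list**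

1 | olivetolic acid (2,4-dihydroxy-6-pentylbenzoic acid) | CCCCCc1cc(O)cc(O)c1C(=O)O | starting material
2 | tert-butyl 2,4-dihydroxy-6-pentylbenzoate | CCCCCc1cc(O)cc(O)c1C(=O)OC(C)(C)C | intermediate
3 | 4-(tert-butyldimethylsilyloxy)but-1-yne | C#CCCO[Si](C)(C)C(C)(C)C | starting material
4 | pentylmagnesium bromide | CCCCC[Mg]Br | starting material
5 | alkenylcopper from syn addition of pentylcopper to 3 (Cu cis to pentyl) | CC(C)(C)[Si](C)(C)OCC/C(CCCCC)=C/[Cu] | intermediate (not isolated)
6 | (E)-3-[2-(tert-butyldimethylsilyloxy)ethyl]oct-2-enoic acid (pentyl cis to CO2H) | CC(C)(C)[Si](C)(C)OCC/C(CCCCC)=C/C(=O)O | intermediate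
7 | tert-butyl 4-({(2E)-3-[2-(tert-butyldimethylsilyloxy)ethyl]oct-2-enoyl}oxy)-2-hydroxy-6-pentylbenzoate | CC(C)(C)[Si](C)(C)OCC/C(CCCCC)=C/C(=O)Oc1cc(CCCCC)c(C(=O)OC(C)(C)C)c(O)c1 | intermediate
8 | tert-butyl 4-({(2E)-3-[2-(tert-butyldimethylsilyloxy)ethyl]oct-2-enoyl}oxy)-2-(methoxymethoxy)-6-pentylbenzoate | CC(C)(C)[Si](C)(C)OCC/C(CCCCC)=C/C(=O)Oc1cc(CCCCC)c(C(=O)OC(C)(C)C)c(OCOC)c1 | intermediate
9 | tert-butyl 4-{[(2E)-3-(2-hydroxyethyl)oct-2-enoyl]oxy}-2-(methoxymethoxy)-6-pentylbenzoate | OCC/C(CCCCC)=C/C(=O)Oc1cc(CCCCC)c(C(=O)OC(C)(C)C)c(OCOC)c1 | intermediate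
10 | (3E)-5-[4-(tert-butoxycarbonyl)-3-(methoxymethoxy)-5-pentylphenoxy]-5-oxo-3-pentylpent-3-enoic acid (ring B aryl half-ester of (E)-3-pentylglutaconic acid) | O=C(O)C/C(CCCCC)=C/C(=O)Oc1cc(CCCCC)c(C(=O)OC(C)(C)C)c(OCOC)c1 | intermediate
11 | tert-butyl 4-{[(2E)-5-chloro-5-oxo-3-pentylpent-2-enoyl]oxy}-2-(methoxymethoxy)-6-pentylbenzoate (ring B aryl ester of (E)-3-pentylglutaconic acid monochloride) | O=C(Cl)C/C(CCCCC)=C/C(=O)Oc1cc(CCCCC)c(C(=O)OC(C)(C)C)c(OCOC)c1 | intermediate (key-step precursor)
12 | chloroacetaldehyde dimethyl acetal | COC(CCl)OC | starting material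
13 | lithium methoxyacetylide | COC#C[Li] | intermediate (not isolated)
14 | methoxy(trimethylsilyl)acetylene | COC#C[Si](C)(C)C | intermediate
15 | vinylketene: tert-butyl 2-(methoxymethoxy)-4-{[(2E)-5-oxo-3-pentylpenta-2,4-dienoyl]oxy}-6-pentylbenzoate (ketenyl group trans to the ester) | O=C=C/C(CCCCC)=C/C(=O)Oc1cc(CCCCC)c(C(=O)OC(C)(C)C)c(OCOC)c1 | intermediate (not isolated)
16 | vinylcyclobutenone: tert-butyl 4-({(2E)-3-[2-methoxy-4-oxo-3-(trimethylsilyl)cyclobut-2-en-1-yl]oct-2-enoyl}oxy)-2-(methoxymethoxy)-6-pentylbenzoate (racemic) | O=C1C([Si](C)(C)C)=C(OC)C1/C(CCCCC)=C/C(=O)Oc1cc(CCCCC)c(C(=O)OC(C)(C)C)c(OCOC)c1 | intermediate (not isolated)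
17 | dienylketene: tert-butyl 4-{[(2E,4E)-5-methoxy-7-oxo-3-pentyl-6-(trimethylsilyl)hepta-2,4,6-trienoyl]oxy}-2-(methoxymethoxy)-6-pentylbenzoate (ketene carbon and C3 of the chain cis across the central alkene) | O=C=C([Si](C)(C)C)/C(OC)=C\C(CCCCC)=C\C(=O)Oc1cc(CCCCC)c(C(=O)OC(C)(C)C)c(OCOC)c1 | intermediate (not isolated)
18 | cyclohexadienone: ring B aryl 4-methoxy-2-oxo-6-pentyl-3-(trimethylsilyl)cyclohexa-3,5-diene-1-carboxylate (racemic keto tautomer of 19) | O=C1C([Si](C)(C)C)=C(OC)C=C(CCCCC)C1C(=O)Oc1cc(CCCCC)c(C(=O)OC(C)(C)C)c(OCOC)c1 | intermediate (not isolated)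
19 | tert-butyl 4-{[2-hydroxy-4-methoxy-6-pentyl-3-(trimethylsilyl)benzoyl]oxy}-2-(methoxymethoxy)-6-pentylbenzoate | CCCCCc1cc(OC(=O)c2c(CCCCC)cc(OC)c([Si](C)(C)C)c2O)cc(OCOC)c1C(=O)OC(C)(C)C | intermediate (key-step product)
20 | tert-butyl 4-[(3-chloro-2-hydroxy-4-methoxy-6-pentylbenzoyl)oxy]-2-(methoxymethoxy)-6-pentylbenzoate | CCCCCc1cc(OC(=O)c2c(CCCCC)cc(OC)c(Cl)c2O)cc(OCOC)c1C(=O)OC(C)(C)C | intermediate
21 | 4-[(3-chloro-2-hydroxy-4-methoxy-6-pentylbenzoyl)oxy]-2-hydroxy-6-pentylbenzoic acid | CCCCCc1cc(OC(=O)c2c(CCCCC)cc(OC)c(Cl)c2O)cc(O)c1C(=O)O | target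

**Step count.** Total: 11 steps. Longest linear sequence: 9 steps (steps 2–7 and 9–11, from 3 and 4).

**Steps most likely to fail**

1. Step 9 (benzannulation).
   - What may go wrong: the vinylketene may isomerise to the geometry in which the ketene lies beside the ester carbonyl and then close to a 6-aryloxy-2-pyranone. Amine-promoted ketene dimerisation may outrun the (2+2) addition to the hindered silylalkyne. The cyclobutenone may open without closing to the arene.
   - Fallback: it gives up the annulation and makes the depside bond by classical condensation, setting out from 2 and returning to the route at 21. Selective O-methylation of the non-chelated C4 hydroxyl of 2 (MeI, K2CO3, acetone) should give tert-butyl 2-hydroxy-4-methoxy-6-pentylbenzoate F1. Phenol-directed ortho-chlorination (N-chlorosuccinimide with a thiourea or secondary-amine catalyst, any C5 isomer being removed at this early stage) should give tert-butyl 3-chloro-2-hydroxy-4-methoxy-6-pentylbenzoate F2. Trifluoroacetic acid then frees 3-chloro-2-hydroxy-4-methoxy-6-pentylbenzoic acid F3. Condensation of F3 with the C4 hydroxyl of a second portion of 2 (DCC, toluene) should give tert-butyl 4-[(3-chloro-2-hydroxy-4-methoxy-6-pentylbenzoyl)oxy]-2-hydroxy-6-pentylbenzoate F4, and trifluoroacetic acid converts F4 into 21.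

2. Step 2 (carbocupration–carboxylation).
   - What may go wrong: insertion of CO2 into the alkenylcopper may be slow, so that protonation on work-up or thermal decay of the organocopper competes. Coordination of the ether oxygen may erode the regiochemical purity of the carbocupration.
   - Fallback: it sets out from 3 and 4 and returns at 6. The alkenylcopper 5 is quenched with iodine at −40 °C to give (E)-tert-butyl{[3-(iodomethylidene)octyl]oxy}dimethylsilane F5, which can be purified from any regioisomer. Iodine–lithium exchange (t-BuLi, Et2O, −78 °C) and carboxylation of the alkenyllithium with CO2, both with retention of geometry, should then give 6.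

3. Step 10 (ipso-chlorodesilylation).
   - What may go wrong: chlorination at C5–H of ring A (para to the C2 hydroxyl) may compete with ipso attack at C3, or adventitious acid may cause protodesilylation before chlorination.
   - Fallback: it sets out from 19 and returns at 20. Brief treatment with dilute CF3CO2H in CH2Cl2 at −20 °C, under which the doubly oxygen-flanked C–Si bond should cleave before the MOM ether or tert-butyl ester, gives tert-butyl 4-[(2-hydroxy-4-methoxy-6-pentylbenzoyl)oxy]-2-(methoxymethoxy)-6-pentylbenzoate F6. Phenol-directed ortho-chlorination of F6 (N-chlorosuccinimide with a thiourea or secondary-amine catalyst; ring B carries no free hydroxyl) should then place chlorine at C3 to give 20.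

**Further compounds**

F1 | step 9 | tert-butyl 2-hydroxy-4-methoxy-6-pentylbenzoate | CCCCCc1cc(OC)cc(O)c1C(=O)OC(C)(C)C
F2 | step 9 | tert-butyl 3-chloro-2-hydroxy-4-methoxy-6-pentylbenzoate | CCCCCc1cc(OC)c(Cl)c(O)c1C(=O)OC(C)(C)C
F3 | step 9 | 3-chloro-2-hydroxy-4-methoxy-6-pentylbenzoic acid | CCCCCc1cc(OC)c(Cl)c(O)c1C(=O)O
F4 | step 9 | tert-butyl 4-[(3-chloro-2-hydroxy-4-methoxy-6-pentylbenzoyl)oxy]-2-hydroxy-6-pentylbenzoate | CCCCCc1cc(OC(=O)c2c(CCCCC)cc(OC)c(Cl)c2O)cc(O)c1C(=O)OC(C)(C)C
F5 | step 2 | (E)-tert-butyl{[3-(iodomethylidene)octyl]oxy}dimethylsilane | CC(C)(C)[Si](C)(C)OCC/C(CCCCC)=C/I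
F6 | step 10 | tert-butyl 4-[(2-hydroxy-4-methoxy-6-pentylbenzoyl)oxy]-2-(methoxymethoxy)-6-pentylbenzoate | CCCCCc1cc(OC(=O)c2c(CCCCC)cc(OC)cc2O)cc(OCOC)c1C(=O)OC(C)(C)C
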